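Target is the easy thing to read: I take it to come from intermediate A, so its slope shows how fast intermediate A is spent.

- cedar: starting material 0.20 M; coupling partner 0.60 M; the very flask that is asked about, followed so far
- flask: starting material 0.20 M; coupling partner 0.600 M; time 30 min

cedar run (percent of the starting material charged)

| time / min | intermediate A / % | target / % | starting material / % |
|---|---|---|---|
| 0.500 | 24 | 2 | 61 |
| 1.33 | 36 | 9 | 30 |
| 3.00 | 37 | 29 | 15 |
| 10.0 | 14 | 69 | 2 |

(scatter of a reading: 1.5 percentage points)

- the numbers in the tables scatter by 1.5 percentage points (one standard deviation)

- when, up to 30 min, the flask holds most intermediate A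
- the amount of intermediate A, in percent of the starting material charged, at that time
- the first time at which intermediate A reaches 12%, in the same percent, in min

The flask is charged like cedar, so I read cedar's rows for it. The first row holds 24% at 0.500 min. A straight line would pass 12% at 0.250 min, but the curve bends over, so I expect slightly sooner. The second and third rows stand level at 36% and 37%, so I put the top midway, at 2.17 min, a shade above those readings.

Between those rows, target's slope over the mean intermediate A gives 0.328 min⁻¹, a half-life of 2.11 min. From the third row to the fourth, the same sum gives 3.09 min, which is longer. A half-life should stretch like that if coupling partner is being consumed, so I treat the step as second-order, first order in [coupling partner] and first order in [intermediate A]. Multiplying the first half-life by the charged [coupling partner] gives 76.1 M·s. This is my clock product, the half-life of intermediate A times the [coupling partner] it meets.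

The forecast gives 2.1 min, 39% and 0.23 min, on the ground that “The peak comes when A's feed equals this loss”.

The flask gives 39.4% at 1.91 min, and reaches 12% at 0.210 min.

    starting material → intermediate A (k = 0.0110 s⁻¹)
    intermediate A → intermediate B (k = 4.60 × 10⁻⁴ s⁻¹)
    coupling partner + intermediate A → intermediate C (k = 0.0100 L mol⁻¹ s⁻¹)
    intermediate B ⇌ intermediate D (K = 7.70, k = 0.00240 s⁻¹)
    intermediate B → side product (k = 8.50 × 10⁻⁴ s⁻¹)
    coupling partner + intermediate C → target (k = 0.120 L mol⁻¹ s⁻¹)
    starting material ⇌ dormant form (K = 0.870, k = 0.00550 s⁻¹)

Between 15.0 min and 30.0 min this flask's [coupling partner] averages 0.260 M, so the product gives a half-life of 4.88 min. Intermediate A falls from 7.69% to 0.858%, a half-life of 4.74 min. The neighbouring flask is charged with 0.24 M of coupling partner, so its half-life starts at 5.28 min, and its peak is 52.4%. By 30.0 min its coupling partner is down to 8.75% of charge, the product gives 60.4 min, and intermediate A stands at 17.0%.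

(The runs were generated by integration on assumed constants; scatter was added.)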